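The route rests on cutting the C1–C6 bond of ring B (C1 carbinol, C2, C3 chloride, C4 bromide, C5, spiro C6). Across the spiro atom the target holds the homoallylic alcohol array O–C1–C6–C7=C8, the retron of a carbonyl-ene reaction. The precursor is an open-chain β-chloro aldehyde hanging from C6 of a 1,4-cyclohexadiene (ring A with C6=C7 and C9=C10Br). Its C3/C4 bromochloride comes from a catalytic enantioselective bromochlorination of a Z allylic alcohol. One catalytic isomerisation closes ring B, builds the quaternary spiro centre beside C11 under control of C4, and turns ring A into the conjugated bromodiene. Oxidation and reagent-controlled reduction then set C1.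

Key step: step 12

Numbering (spiro[5.5]undecane numbering of the target, used for all compounds): ring B = C1 (CHOH), C2 (CH2), C3 (CClCH3), C4 (CHBr), C5 (CH2), C6 (spiro). Ring A = C6, C7 (C–CH3), C8 (CH), C9 (CH), C10 (CBr), C11 (CMe2).

Assumption: the antipode of the Schiff base ligand in step 9 is the one whose titanium complex brominates the face of the C3=C4 bond that leads to (2S,3S)-13. Its sense is to be fixed in a model run, and the mirror-image ligand would serve the other series.

Step 1
Reactants: 1 3-ethoxycyclohex-2-en-1-one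
Product: 2 rac-3-ethoxy-6-methylcyclohex-2-en-1-one
Conditions: LiN(iPr)2 (1.1 equiv), THF, −78 °C; MeI, −78 to 0 °C
Reagents that add atoms: iodomethane, CI
Why: Kinetic deprotonation of the vinylogous ester at the α′ carbon and SN2 methylation of the cross-conjugated lithium enolate (alkylation half of the Stork–Danheiser sequence) install the future C7 methyl group; the new stereocentre is racemic and is erased in step 3.

Step 2
Reactants: 2 rac-3-ethoxy-6-methylcyclohex-2-en-1-one
Product: 4 rac-4-methyl-3-vinylcyclohex-2-en-1-one, via tertiary allylic alcohol 3 (not isolated)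
Conditions: CH2=CHMgBr, THF, 0 °C; then 1 M aq HCl, 0 °C to rt
Reagents that add atoms: vinylmagnesium bromide, C=C[Mg]Br
Why: 1,2-Addition of the Grignard reagent to the vinylogous ester carbonyl followed by acid-induced loss of ethanol with allylic transposition (Stork–Danheiser enone transposition) puts the vinyl group (future C5 and C4) on C6 and moves the carbonyl group to C10.

Step 3
Reactants: 4 rac-4-methyl-3-vinylcyclohex-2-en-1-one
Product: 6 2,2,4-trimethyl-3-vinylcyclohex-3-en-1-one, via monomethyl ketone 5 (not isolated)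
Conditions: KOtBu (2.3 equiv), tBuOH/THF, 0 °C; MeI (excess), 0 °C to rt
Reagents that add atoms: iodomethane, CI
Why: Deconjugative α,α-dimethylation of an enone through its extended potassium enolate: γ-deprotonation can only take place at the ring C7–H because the vinyl group carries no γ-hydrogen, both methyl groups enter at the α carbon C11, and the double bond is left as the tetrasubstituted C6=C7 bond, which removes the racemic stereocentre.

Step 4
Reactants: 6 2,2,4-trimethyl-3-vinylcyclohex-3-en-1-one
Product: 7 4-bromo-2-ethenyl-1,3,3-trimethylcyclohexa-1,4-diene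
Conditions: P(OPh)3, Br2, CH2Cl2, −60 °C; then 6, Et3N, −60 °C to reflux
Reagents that add atoms: bromine, BrBr
Why: Ketone to vinyl bromide conversion with the preformed triphenyl phosphite–bromine adduct (O-phosphonium activation, bromide addition, E2 loss of HBr with Et3N) can only give the C9=C10 bromide because C11 is quaternary, and the diene should survive because no free Br2 is left when 6 is added.

Step 5
Reactants: 7 4-bromo-2-ethenyl-1,3,3-trimethylcyclohexa-1,4-diene
Product: 9 2-(5-bromo-2,6,6-trimethylcyclohexa-1,4-dien-1-yl)ethan-1-ol, via alkylborane 8 (not isolated)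
Conditions: 9-BBN-H, THF, 0 °C to rt; then NaOH, 30% H2O2, 0 °C
Reagents that add atoms: hydrogen peroxide, OO
Why: Anti-Markovnikov hydroboration–oxidation: the bulky borane adds only to the monosubstituted C4=C5 bond with boron at the terminal C4, while the tetrasubstituted C6=C7 and the bromine-deactivated C9=C10 bonds are too hindered or too electron-poor to react.

Step 6
Reactants: 9 2-(5-bromo-2,6,6-trimethylcyclohexa-1,4-dien-1-yl)ethan-1-ol
Product: 10 (5-bromo-2,6,6-trimethylcyclohexa-1,4-dien-1-yl)acetaldehyde
Conditions: Dess–Martin periodinane, CH2Cl2, 0 °C to rt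
Reagents that add atoms: none
Why: Dess–Martin oxidation stops at the aldehyde under near-neutral conditions, so the β,γ-unsaturated aldehyde should not slip into conjugation.

Step 7
Reactants: 10 (5-bromo-2,6,6-trimethylcyclohexa-1,4-dien-1-yl)acetaldehyde
Product: 11 ethyl (Z)-4-(5-bromo-2,6,6-trimethylcyclohexa-1,4-dien-1-yl)-2-methylbut-2-enoate
Conditions: (CF3CH2O)2P(O)CH(CH3)CO2Et, KN(SiMe3)2, 18-crown-6, THF, −78 °C
Reagents that add atoms: ethyl 2-[bis(2,2,2-trifluoroethoxy)phosphoryl]propanoate, CCOC(=O)C(C)P(=O)(OCC(F)(F)F)OCC(F)(F)F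
Why: Still–Gennari olefination: fast, irreversible elimination from the kinetically favoured adduct of the electron-poor bis(trifluoroethyl) phosphonate gives the Z trisubstituted enoate (ester cis to C5), the geometry that later maps onto the trans C3/C4 bromochloride of ring B.

Step 8
Reactants: 11 ethyl (Z)-4-(5-bromo-2,6,6-trimethylcyclohexa-1,4-dien-1-yl)-2-methylbut-2-enoate
Product: 12 (Z)-4-(5-bromo-2,6,6-trimethylcyclohexa-1,4-dien-1-yl)-2-methylbut-2-en-1-ol
Conditions: iBu2AlH (2.2 equiv), CH2Cl2, −78 °C; aq potassium sodium tartrate work-up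
Reagents that add atoms: none
Why: 1,2-Reduction of the enoate with two hydride equivalents gives the allylic alcohol with retention of the Z geometry and leaves the vinyl bromide untouched.

Step 9
Reactants: 12 (Z)-4-(5-bromo-2,6,6-trimethylcyclohexa-1,4-dien-1-yl)-2-methylbut-2-en-1-ol
Product: 13 (2S,3S)-3-bromo-4-(5-bromo-2,6,6-trimethylcyclohexa-1,4-dien-1-yl)-2-chloro-2-methylbutan-1-ol
Conditions: NBS (1.05 equiv), ClTi(OiPr)3 (1.1 equiv), enantiopure tridentate salicylaldimine–amino alcohol (O,N,O Schiff base) ligand (20 mol %), hexanes, −20 °C, dark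
Reagents that add atoms: N-bromosuccinimide, O=C1CCC(=O)N1Br; chlorotitanium triisopropoxide, CC(C)O[Ti](Cl)(OC(C)C)OC(C)C
Why: Titanium-mediated catalytic enantioselective bromochlorination of an allylic alcohol: the alkoxide of 12 binds the chiral titanium Schiff base complex, NBS delivers electrophilic bromine to one face of the bound C3=C4 bond, and titanium-bound chloride opens the bromonium ion anti at the tertiary carbon C3, so the Z geometry is translated into the (3S,4S) bromochloride, while the unbound, shielded C6=C7 and the deactivated C9=C10Br bonds should stay untouched.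

Step 10
Reactants: 13 (2S,3S)-3-bromo-4-(5-bromo-2,6,6-trimethylcyclohexa-1,4-dien-1-yl)-2-chloro-2-methylbutan-1-ol
Product: 14 (2S,3S)-3-bromo-4-(5-bromo-2,6,6-trimethylcyclohexa-1,4-dien-1-yl)-2-chloro-2-methylbutanal
Conditions: Dess–Martin periodinane, CH2Cl2, 0 °C to rt
Reagents that add atoms: none
Why: Dess–Martin oxidation of the primary alcohol; the resulting α-chloro aldehyde has a fully substituted α carbon and therefore cannot epimerise or lose HCl by enolisation.

Step 11
Reactants: 14 (2S,3S)-3-bromo-4-(5-bromo-2,6,6-trimethylcyclohexa-1,4-dien-1-yl)-2-chloro-2-methylbutanal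
Product: 16 (3S,4S)-4-bromo-5-(5-bromo-2,6,6-trimethylcyclohexa-1,4-dien-1-yl)-3-chloro-3-methylpentanal, via methyl enol ether 15 (not isolated)
Conditions: MeOCH2PPh3Cl, KN(SiMe3)2, THF, 0 °C; 14, −78 to 0 °C; then 2 M aq HCl, THF, 0 °C
Reagents that add atoms: (methoxymethyl)triphenylphosphonium chloride, COC[P+](c1ccccc1)(c1ccccc1)c1ccccc1.[Cl-]; water, O
Why: Wittig methoxymethylenation and acid hydrolysis of the enol ether (one-carbon aldehyde homologation) add C1; the non-enolisable aldehyde tolerates the ylide, C3 and C4 are not touched, and cold dilute acid should keep the β-chloro aldehyde from losing HCl.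

Step 12
Reactants: 16 (3S,4S)-4-bromo-5-(5-bromo-2,6,6-trimethylcyclohexa-1,4-dien-1-yl)-3-chloro-3-methylpentanal
Product: 17 (1R,3S,4S,6R)-4,10-dibromo-3-chloro-3,7,11,11-tetramethylspiro[5.5]undeca-7,9-dien-1-ol (C1 epimer of the target)
Conditions: Sc(OTf)3 (10 mol %), 4 Å MS, CH2Cl2, −78 to −30 °C
Reagents that add atoms: none
Why: Sc(OTf)3 binds the aldehyde oxygen, the C6=C7 π bond attacks C1 and the oxygen takes the doubly allylic pseudo-axial hydrogen of C8 through a six-centre array (concerted or via a short-lived C7 cation), so that C1–C6 forms, C6=C7 moves to C7=C8 and the 1,4-diene of ring A becomes the conjugated 7,9-diene in one isomerisation. The closest known reaction type is the Lewis acid catalysed type 1 intramolecular carbonyl-ene cyclisation of citronellal to isopulegol, here run on a tetrasubstituted ring olefin so that a spiro centre results. Ring B closes in a 6-exo mode (both O and C7 stay outside the new ring) through a chair with C4–Br and C3–Cl equatorial, C3–CH3 axial, C11 equatorial and C7 axial. C6 is controlled by the C4 stereocentre, because attack on the other face of ring A would either place C4–Br 1,3-diaxial to a ring A carbon or push C2 against the C11 methyl groups, so the 6R centre should prevail. C1 is controlled by the cyclic hydrogen transfer, which needs the oxygen gauche to C7 on the C8 side and therefore gives the equatorial 1R alcohol, the C1 epimer of the target, to be corrected in steps 13 and 14. The step needs hydrogen transfer from C8 and not from C7–CH3 (secured by the same geometry and by the weak bis-allylic C–H bond), six- and not seven-membered closure (attack at C7 would need a strained endo mode) and survival of the β-chloro aldehyde (low temperature, oxophilic catalyst, no base).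

Step 13
Reactants: 17 (1R,3S,4S,6R)-4,10-dibromo-3-chloro-3,7,11,11-tetramethylspiro[5.5]undeca-7,9-dien-1-ol
Product: 18 (3S,4S,6R)-4,10-dibromo-3-chloro-3,7,11,11-tetramethylspiro[5.5]undeca-7,9-dien-1-one
Conditions: Dess–Martin periodinane, CH2Cl2, 0 °C
Reagents that add atoms: none
Why: Dess–Martin oxidation removes the mis-set C1 centre under base-free conditions, so neither β-elimination of HCl nor Grob-type fragmentation of the 1,3-chlorohydrin can start, and C3, C4 and the non-enolisable C6 are untouched.

Step 14
Reactants: 18 (3S,4S,6R)-4,10-dibromo-3-chloro-3,7,11,11-tetramethylspiro[5.5]undeca-7,9-dien-1-one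
Product: 20 (1S,3S,4S,6R)-4,10-dibromo-3-chloro-3,7,11,11-tetramethylspiro[5.5]undeca-7,9-dien-1-ol (target), via catechol borate 19 (not isolated)
Conditions: (R)-Me-CBS oxazaborolidine [(3aR)-1-methyl-3,3-diphenyltetrahydro-1H,3H-pyrrolo[1,2-c][1,3,2]oxazaborole, 0.2–1.0 equiv], catecholborane, toluene, −78 to −40 °C; pH 7 buffer work-up
Reagents that add atoms: none
Why: Corey–Bakshi–Shibata reduction: the (R)-oxazaborolidine binds the ketone with quaternary C6 as the large and C2H2 as the small flank and delivers hydride along the equatorial trajectory on the C7 side of C1, which is also the side left open by the axial C3 methyl group, so reagent and substrate control should reinforce each other and give the axial 1S alcohol, while the neutral borane spares the β-chloro ketone, both C–Br bonds and the hindered diene.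

Compound list
1 | 3-ethoxycyclohex-2-en-1-one | CCOC1=CC(=O)CCC1 | starting material
2 | rac-3-ethoxy-6-methylcyclohex-2-en-1-one | CCOC1=CC(=O)C(C)CC1 | intermediate
3 | 3-ethoxy-6-methyl-1-vinylcyclohex-2-en-1-ol (racemic diastereomer mixture, not isolated) | CCOC1=CC(O)(C=C)C(C)CC1 | intermediate
4 | rac-4-methyl-3-vinylcyclohex-2-en-1-one | CC1CCC(=O)C=C1C=C | intermediate
5 | 2,4-dimethyl-3-vinylcyclohex-3-en-1-one (racemic, not isolated) | CC1=C(C=C)C(C)C(=O)CC1 | intermediate
6 | 2,2,4-trimethyl-3-vinylcyclohex-3-en-1-one | CC1=C(C=C)C(C)(C)C(=O)CC1 | intermediate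
7 | 4-bromo-2-ethenyl-1,3,3-trimethylcyclohexa-1,4-diene | CC1=C(C=C)C(C)(C)C(Br)=CC1 | intermediate
8 | 9-[2-(5-bromo-2,6,6-trimethylcyclohexa-1,4-dien-1-yl)ethyl]-9-borabicyclo[3.3.1]nonane (not isolated) | CC1=C(CCB2C3CCCC2CCC3)C(C)(C)C(Br)=CC1 | intermediate
9 | 2-(5-bromo-2,6,6-trimethylcyclohexa-1,4-dien-1-yl)ethan-1-ol | CC1=C(CCO)C(C)(C)C(Br)=CC1 | intermediate
10 | (5-bromo-2,6,6-trimethylcyclohexa-1,4-dien-1-yl)acetaldehyde | CC1=C(CC=O)C(C)(C)C(Br)=CC1 | intermediate
11 | ethyl (Z)-4-(5-bromo-2,6,6-trimethylcyclohexa-1,4-dien-1-yl)-2-methylbut-2-enoate | CC1=C(C/C=C(/C)C(=O)OCC)C(C)(C)C(Br)=CC1 | intermediate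
12 | (Z)-4-(5-bromo-2,6,6-trimethylcyclohexa-1,4-dien-1-yl)-2-methylbut-2-en-1-ol | CC1=C(C/C=C(/C)CO)C(C)(C)C(Br)=CC1 | intermediate
13 | (2S,3S)-3-bromo-4-(5-bromo-2,6,6-trimethylcyclohexa-1,4-dien-1-yl)-2-chloro-2-methylbutan-1-ol | CC1=C(C[C@H](Br)[C@@](C)(Cl)CO)C(C)(C)C(Br)=CC1 | intermediate
14 | (2S,3S)-3-bromo-4-(5-bromo-2,6,6-trimethylcyclohexa-1,4-dien-1-yl)-2-chloro-2-methylbutanal | CC1=C(C[C@H](Br)[C@@](C)(Cl)C=O)C(C)(C)C(Br)=CC1 | intermediate
15 | (3S,4S)-4-bromo-5-(5-bromo-2,6,6-trimethylcyclohexa-1,4-dien-1-yl)-3-chloro-1-methoxy-3-methylpent-1-ene (E/Z mixture, not isolated) | CC1=C(C[C@H](Br)[C@@](C)(Cl)C=COC)C(C)(C)C(Br)=CC1 | intermediate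
16 | (3S,4S)-4-bromo-5-(5-bromo-2,6,6-trimethylcyclohexa-1,4-dien-1-yl)-3-chloro-3-methylpentanal | CC1=C(C[C@H](Br)[C@@](C)(Cl)CC=O)C(C)(C)C(Br)=CC1 | intermediate
17 | (1R,3S,4S,6R)-4,10-dibromo-3-chloro-3,7,11,11-tetramethylspiro[5.5]undeca-7,9-dien-1-ol | CC1=CC=C(Br)C(C)(C)[C@@]12C[C@H](Br)[C@@](C)(Cl)C[C@H]2O | intermediate
18 | (3S,4S,6R)-4,10-dibromo-3-chloro-3,7,11,11-tetramethylspiro[5.5]undeca-7,9-dien-1-one | CC1=CC=C(Br)C(C)(C)[C@@]12C[C@H](Br)[C@@](C)(Cl)CC2=O | intermediate
19 | 2-{[(1S,3S,4S,6R)-4,10-dibromo-3-chloro-3,7,11,11-tetramethylspiro[5.5]undeca-7,9-dien-1-yl]oxy}-1,3,2-benzodioxaborole (not isolated) | CC1=CC=C(Br)C(C)(C)[C@@]12C[C@H](Br)[C@@](C)(Cl)C[C@@H]2OB3Oc4ccccc4O3 | intermediate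
20 | (1S,3S,4S,6R)-4,10-dibromo-3-chloro-3,7,11,11-tetramethylspiro[5.5]undeca-7,9-dien-1-ol | CC1=CC=C(Br)C(C)(C)[C@@]12C[C@H](Br)[C@@](C)(Cl)C[C@@H]2O | target

Total step count: 14. Longest linear sequence: 14 steps (from 1).

Steps most likely to fail

Step 12 (key step). Loss of HCl from the β-chloro aldehyde, ionisation at C3, or plain failure of C–C bond formation next to the quaternary C11 may outrun the ene process. The facial bias exerted by C4 may also be weaker than planned. The fallback replaces the Lewis acid bound aldehyde by an acylium ion. Setting out from 16, a Pinnick oxidation (NaClO2, NaH2PO4, 2-methylbut-2-ene, tBuOH/H2O) would give the carboxylic acid F1. 1-Chloro-N,N,2-trimethylprop-1-en-1-amine in CH2Cl2 would convert it under neutral conditions into the acid chloride F2. SnCl4 and 2,6-di-tert-butylpyridine in CH2Cl2 at −78 °C (intramolecular aliphatic Friedel–Crafts acylation of C6=C7 with loss of the C8 proton) would then close ring B irreversibly. This comes back to the route at 18, so step 13 falls away.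

Step 14. Hydride may enter along the axial trajectory and return the 1R series. Alternatively, the neopentyl ketone may react so slowly that hydroboration of the ring A diene or β-elimination of HCl competes. The fallback inverts C1 instead of reducing it. Setting out from 17, a Mitsunobu reaction (PPh3, diisopropyl azodicarboxylate, chloroacetic acid, toluene, 0 °C to rt) would give the inverted 1S chloroacetate F3. Thiourea with NaHCO3 in EtOH/THF would cleave it without generating an alkoxide. This arrives at 20 and bypasses steps 13 and 14.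

Step 9. Electrophilic bromine may attack the electron-rich C6=C7 bond or the bis-allylic C8 position. Enantiofacial control may also erode with the Z-configured 2-methyl allylic alcohol. The fallback uses no electrophilic halogen at all.
- Setting out from 12, a Sharpless asymmetric epoxidation (Ti(OiPr)4, L-(+)-diethyl tartrate, tBuOOH, 4 Å MS, CH2Cl2, −20 °C) would give the (2S,3R)-epoxy alcohol F4.
- Li2NiBr4 in THF would open it with inversion at the less substituted C4 to the bromodiol F5.
- tBuMe2SiCl and imidazole would give the primary silyl ether F6.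
- 1-Chloro-N,N,2-trimethylprop-1-en-1-amine would exchange the tertiary hydroxyl group for chloride with net retention through the C3/C4 bromonium ion, giving the tertiary chloride F7.
- HF·pyridine would come back to the route at 13.

Further compounds
F1 | step 12 | (3S,4S)-4-bromo-5-(5-bromo-2,6,6-trimethylcyclohexa-1,4-dien-1-yl)-3-chloro-3-methylpentanoic acid | CC1=C(C[C@H](Br)[C@@](C)(Cl)CC(=O)O)C(C)(C)C(Br)=CC1
F2 | step 12 | (3S,4S)-4-bromo-5-(5-bromo-2,6,6-trimethylcyclohexa-1,4-dien-1-yl)-3-chloro-3-methylpentanoyl chloride | CC1=C(C[C@H](Br)[C@@](C)(Cl)CC(=O)Cl)C(C)(C)C(Br)=CC1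
F3 | step 14 | (1S,3S,4S,6R)-4,10-dibromo-3-chloro-3,7,11,11-tetramethylspiro[5.5]undeca-7,9-dien-1-yl chloroacetate | CC1=CC=C(Br)C(C)(C)[C@@]12C[C@H](Br)[C@@](C)(Cl)C[C@@H]2OC(=O)CCl
F4 | step 9 | {(2S,3R)-3-[(5-bromo-2,6,6-trimethylcyclohexa-1,4-dien-1-yl)methyl]-2-methyloxiran-2-yl}methanol | CC1=C(C[C@H]2O[C@@]2(C)CO)C(C)(C)C(Br)=CC1
F5 | step 9 | (2S,3S)-3-bromo-4-(5-bromo-2,6,6-trimethylcyclohexa-1,4-dien-1-yl)-2-methylbutane-1,2-diol | CC1=C(C[C@H](Br)[C@@](C)(O)CO)C(C)(C)C(Br)=CC1
F6 | step 9 | (2S,3S)-3-bromo-4-(5-bromo-2,6,6-trimethylcyclohexa-1,4-dien-1-yl)-1-[(tert-butyldimethylsilyl)oxy]-2-methylbutan-2-ol | CC1=C(C[C@H](Br)[C@@](C)(O)CO[Si](C)(C)C(C)(C)C)C(C)(C)C(Br)=CC1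
F7 | step 9 | [(2S,3S)-3-bromo-4-(5-bromo-2,6,6-trimethylcyclohexa-1,4-dien-1-yl)-2-chloro-2-methylbutoxy](tert-butyl)dimethylsilane | CC1=C(C[C@H](Br)[C@@](C)(Cl)CO[Si](C)(C)C(C)(C)C)C(C)(C)C(Br)=CC1
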